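The methoxyindole (ring A) is disconnected across C2–C3. These two adjacent CH carbons, lying between N1 and C3a, are traced back to a formamide carbon on N1 and an aldehyde carbon on C3a of a pentasubstituted benzene that already carries the N-linked bromoindole (ring B) at C4, bromine at C5 and methoxy at C7. Low-valent titanium joins the two carbonyl carbons and strips both oxygens in one operation, closing the pyrrole ring with C2 and C3 unsubstituted and N1–H free. The precursor, an ortho-formamido benzaldehyde, is assembled in five steps from 2-fluoro-5-methoxybenzaldehyde and 5-bromoindole; a single C3 bromination then completes the target.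

Key step: step 6

Remark: ring A locants are unprimed and ring B locants primed; the target SMILES carries no stereodescriptor, so the C4–N1' axis is left undefined and the material is made as a racemate should rotation about it be slow.

Step 1
Reactants: 1 2-fluoro-5-methoxybenzaldehyde
Product: 2 6-fluoro-3-methoxy-2-nitrobenzaldehyde
Conditions: KNO3 (1.05 equiv), conc. H2SO4, −10 → 0 °C; separation from any isomer nitrated para to the formyl group
Reagents that add atoms: potassium nitrate KNO3, [K+].[O-][N+](=O)[O-]
Why: Electrophilic aromatic nitration is steered by the methoxy group, whose para position is blocked by fluorine, and of its two ortho positions the one next to the formyl group is the site that 3-alkoxybenzaldehydes normally prefer.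

Step 2
Reactants: 2 6-fluoro-3-methoxy-2-nitrobenzaldehyde; 3 5-bromo-1H-indole
Product: 4 6-(5-bromoindol-1-yl)-3-methoxy-2-nitrobenzaldehyde
Conditions: Cs2CO3 (1.5 equiv), DMSO, 60–80 °C
Reagents that add atoms: none
Why: Nucleophilic aromatic substitution (addition–elimination) by the indolide nitrogen at the fluorine-bearing carbon, whose Meisenheimer intermediate is stabilised by the ortho formyl group and inductively by the meta nitro group, with fluoride as the best leaving group for this mechanism.

Step 3
Reactants: 4 6-(5-bromoindol-1-yl)-3-methoxy-2-nitrobenzaldehyde
Product: 5 2-amino-6-(5-bromoindol-1-yl)-3-methoxybenzaldehyde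
Conditions: Fe powder (5 equiv), NH4Cl, EtOH/H2O, 75 °C; product used promptly
Reagents that add atoms: none
Why: Béchamp-type iron reduction takes the nitro group through the nitroso and hydroxylamine stages to the amine at near-neutral pH, where the aryl bromide and the aldehyde are left alone and the doubly flanked amino aldehyde should resist self-condensation.

Step 4
Reactants: 5 2-amino-6-(5-bromoindol-1-yl)-3-methoxybenzaldehyde
Product: 6 2-amino-5-bromo-6-(3,5-dibromoindol-1-yl)-3-methoxybenzaldehyde
Conditions: NBS (2.05 equiv), DMF, −10 → 0 °C, dark
Reagents that add atoms: N-bromosuccinimide, O=C1CCC(=O)N1Br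
Why: Two electrophilic aromatic brominations should occur, one at C3' (the most nucleophilic carbon of ring B) and one at the only free position para to the amino group (also meta to the formyl group), while the remaining ring hydrogen is meta to the amine and para to the formyl group.

Step 5
Reactants: 6 2-amino-5-bromo-6-(3,5-dibromoindol-1-yl)-3-methoxybenzaldehyde
Product: 7 N-[4-bromo-3-(3,5-dibromoindol-1-yl)-2-formyl-6-methoxyphenyl]formamide
Conditions: HCO2H/Ac2O (premixed at 50 °C, cooled; 3 equiv), THF, 0 °C → rt
Reagents that add atoms: acetic formic anhydride, CC(=O)OC=O
Why: N-Acylation by a mixed anhydride, which delivers its less hindered and more electrophilic formyl group and is reactive enough for an aniline that is flanked on both sides and hydrogen-bonded to the ortho aldehyde.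

Step 6
Reactants: 7 N-[4-bromo-3-(3,5-dibromoindol-1-yl)-2-formyl-6-methoxyphenyl]formamide
Product: 8 5-bromo-4-(3,5-dibromoindol-1-yl)-7-methoxy-1H-indole
Conditions: TiCl3 (4 equiv), Zn dust (8 equiv), DME, reflux, 2 h; then 7 in DME by syringe pump over 6 h at reflux (final concentration about 0.01 M); filtration through silica
Reagents that add atoms: none
Why: Low-valent titanium made from TiCl3 and Zn transfers electrons to the aldehyde on C3a, and the titanium-bound ketyl carbon attacks the carbonyl carbon of the neighbouring formamide on N1, so that two carbons that are both electrophilic in 7 become bonded as C3–C2; the titanium-held 2,3-dioxygenated indoline then gives up both oxygens to the oxophilic metal and the aromatic C2=C3 bond results. The closest known reaction type is the titanium-induced oxo-amide coupling of 2-acylamino aryl carbonyl compounds to indoles, an intramolecular McMurry-type reaction, here with the less usual pairing of a formamide and an aldehyde. The pyrrole ring of ring A closes in a 5-exo-trig mode, the ketyl carbon adding to a C=O whose oxygen stays outside the new ring. No stereocenter is formed. The step needs intramolecular carbonyl–carbonyl coupling to beat intermolecular pinacol coupling and C–Br reduction: the ortho placement of the two formyl groups makes the five-membered closure fast, ring B at C4 and the formamide shield the aldehyde from dimerisation, slow addition keeps 7 dilute, and TiCl3/Zn normally reacts at carbonyl groups well before aryl bromides. The free N–H is tolerated, so 8 needs no deprotection.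

Step 7
Reactants: 8 5-bromo-4-(3,5-dibromoindol-1-yl)-7-methoxy-1H-indole
Product: 9 rivularin B, 3,5-dibromo-4-(3,5-dibromoindol-1-yl)-7-methoxy-1H-indole
Conditions: NBS (1.0 equiv), DMF, −40 → 0 °C, dark
Reagents that add atoms: N-bromosuccinimide, O=C1CCC(=O)N1Br
Why: Electrophilic bromination should go to C3, the most nucleophilic carbon left, because C3' is already brominated, C2 and C2' are far less reactive and C6 is wedged between methoxy and bromine; one equivalent at low temperature without acid protects the sensitive 3-bromoindole.

Compound list
1 | 2-fluoro-5-methoxybenzaldehyde | COc1ccc(F)c(C=O)c1 | starting material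
2 | 6-fluoro-3-methoxy-2-nitrobenzaldehyde | COc1ccc(F)c(C=O)c1[N+](=O)[O-] | intermediate
3 | 5-bromo-1H-indole | Brc1ccc2[nH]ccc2c1 | starting material
4 | 6-(5-bromoindol-1-yl)-3-methoxy-2-nitrobenzaldehyde | COc1ccc(-n2ccc3cc(Br)ccc32)c(C=O)c1[N+](=O)[O-] | intermediate
5 | 2-amino-6-(5-bromoindol-1-yl)-3-methoxybenzaldehyde | COc1ccc(-n2ccc3cc(Br)ccc32)c(C=O)c1N | intermediate
6 | 2-amino-5-bromo-6-(3,5-dibromoindol-1-yl)-3-methoxybenzaldehyde | COc1cc(Br)c(-n2cc(Br)c3cc(Br)ccc32)c(C=O)c1N | intermediate
7 | N-[4-bromo-3-(3,5-dibromoindol-1-yl)-2-formyl-6-methoxyphenyl]formamide | O=CNc1c(OC)cc(Br)c(-n2cc(Br)c3cc(Br)ccc32)c1C=O | intermediate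
8 | 5-bromo-4-(3,5-dibromoindol-1-yl)-7-methoxy-1H-indole | COc1cc(Br)c(-n2cc(Br)c3cc(Br)ccc32)c2cc[nH]c12 | intermediate
9 | rivularin B, 3,5-dibromo-4-(3,5-dibromoindol-1-yl)-7-methoxy-1H-indole | COc1cc(Br)c(-n2cc(Br)c3cc(Br)ccc32)c2c(Br)c[nH]c12 | target

Total step count: 7. Longest linear sequence: 7 steps, from 1 to 9; 3 enters at step 2.

Steps most likely to fail

1. Step 6. Intermolecular ketyl dimerisation or plain reduction of the aldehyde may outrun attack on the formamide, and the reducing metal may strip bromine, most easily from C3' of ring B. The fallback sets out from 6 and returns at 8, and it uses no reducing metal. Wittig methoxymethylenation of the aldehyde of 6 (Ph3P(CH2OMe)Cl, KOtBu, THF, 0 °C) should give the enol ether 4-bromo-3-(3,5-dibromoindol-1-yl)-6-methoxy-2-(2-methoxyethenyl)aniline F1 as an E/Z mixture. Aqueous acid (TFA/H2O, CH2Cl2, rt) should then unmask the arylacetaldehyde, which condenses with the free amine and loses methanol to give 8. In this variant C2 comes from the ylide carbon and the ring closes at N1–C2 by condensation.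

2. Step 2. Displacement of fluoride may be sluggish because the nitro group is meta and the methoxy group para to the leaving group, and the strongly basic indolide may instead attack the nitro-bearing carbon or degrade the aldehyde. The fallback sets out from 2 and returns at 4. The neutral secondary amine 5-bromoindoline (Brc1ccc2NCCc2c1, commercial) with K2CO3 in DMSO at 90 °C should displace fluoride in the way secondary amines routinely do with 2-fluorobenzaldehydes, giving 6-(5-bromo-2,3-dihydroindol-1-yl)-3-methoxy-2-nitrobenzaldehyde F2. Dehydrogenation of the indoline ring with DDQ (toluene, rt → 60 °C) should then give 4.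

3. Step 1. Nitration may take place at the other position ortho to methoxy (para to the formyl group) or oxidise the aldehyde, leaving too little of the required isomer. The fallback sets out from 3 and returns at 4, using commercial 3-methoxy-2-nitrobenzaldehyde (COc1cccc(C=O)c1[N+](=O)[O-]), in which nitro, formyl and methoxy already stand in the required order. Iodination para to methoxy (NIS, TfOH, 0 °C → rt), the position that halogenation of 3-methoxybenzaldehydes favours, should give 6-iodo-3-methoxy-2-nitrobenzaldehyde F3. An Ullmann–Goldberg N-arylation of 3 (CuI 10 mol %, N,N-dimethylglycine 20 mol %, K3PO4, dioxane, 90 °C) should then give 4, the aryl iodide reacting well ahead of the C5'–Br bond. The tertiary-amine ligand is chosen because it cannot condense with the aldehyde.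

Further compounds
F1 | step 6 | 4-bromo-3-(3,5-dibromoindol-1-yl)-6-methoxy-2-(2-methoxyethenyl)aniline (E/Z mixture) | COC=Cc1c(N)c(OC)cc(Br)c1-n1cc(Br)c2cc(Br)ccc21
F2 | step 2 | 6-(5-bromo-2,3-dihydroindol-1-yl)-3-methoxy-2-nitrobenzaldehyde | COc1ccc(N2CCc3cc(Br)ccc32)c(C=O)c1[N+](=O)[O-]
F3 | step 1 | 6-iodo-3-methoxy-2-nitrobenzaldehyde | COc1ccc(I)c(C=O)c1[N+](=O)[O-]
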